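**Retrosynthetic overview**
1. Locants: plain numbers refer to the 4'-methoxyflavone half (linked at C6), double-primed numbers to the 7''-methoxy-4'''-hydroxyflavone half (linked at C8''). Feature: without its pyranone, ring A of the first half is a 4-aryl-3,5-dioxyphenol with a mirror plane through C8a, C6 and the biaryl axis. C8a (para to the axis) must carry O1 and its neighbour C4a must carry the C4 carbonyl carbon, so this vicinal O/acyl pair corresponds to the two ends of an aryne.
2. Key disconnection: O1–C8a, C4–C4a and O1–C2 are cut together, giving the C4a≡C8a aryne (from an o-silylaryl triflate) and 3-(4-methoxyphenyl)propiolic acid. Ring C of this half is the only ring that is built, and it is closed last.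
3. The C6–C8'' axis comes from a Suzuki–Miyaura coupling of 8-borylated di-O-benzylgenkwanin with a 4-bromo-2-silylphenol. Triflation follows the coupling.
4. The silylphenol comes from 2-bromoresorcinol by MOM protection, C–H borylation/oxidation para to bromine, iodination at either of the two equivalent ortho carbons, and a retro-Brook shift. Silicon is installed before the flavone is attached, so no organolithium reagent meets a chromone carbonyl.
5. Endgame: hydrogenolysis of the two benzyl ethers, then acid cleavage of the two MOM ethers.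

Key step: step 10

Assumption: the SMILES gives no descriptor for the hindered C6–C8'' axis, so the racemic mixture of atropisomers is the goal. There is no stereocentre to set.

Step 1
Reactants: 1 2-bromoresorcinol (2-bromobenzene-1,3-diol)
Product: 2 2-bromo-1,3-bis(methoxymethoxy)benzene
Conditions: NaH (2.4 equiv), MOMCl (2.4 equiv), DMF, 0 °C to rt
Reagents that add atoms: chloromethyl methyl ether (MOMCl), COCCl
Why: Williamson-type O-alkylation of both phenoxides; an acetal group is used instead of an arylmethyl group because the next step would also borylate the unhindered C–H bonds of a benzyl ring.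

Step 2
Reactants: 2 2-bromo-1,3-bis(methoxymethoxy)benzene
Product: 4 4-bromo-3,5-bis(methoxymethoxy)phenol, via aryl pinacol boronate 3 (not isolated)
Conditions: [Ir(OMe)(cod)]2 (1.5 mol %), dtbpy (3 mol %), B2pin2 (0.7 equiv), THF, 80 °C (sealed); then 30% H2O2, aq NaOH, THF, 0 °C
Reagents that add atoms: bis(pinacolato)diboron, CC1(C)OB(OC1(C)C)B1OC(C)(C)C(C)(C)O1 (boron of 3); hydrogen peroxide, OO (phenol oxygen of 4)
Why: Iridium-catalysed aromatic C–H borylation is governed by sterics, so in this 1,2,3-trisubstituted ring only the carbon para to bromine (no ortho substituent) should react with the C–Br bond tolerated, and basic peroxide then turns C–B into C–O without touching the MOM acetals.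

Step 3
Reactants: 4 4-bromo-3,5-bis(methoxymethoxy)phenol
Product: 5 4-bromo-2-iodo-3,5-bis(methoxymethoxy)phenol
Conditions: NIS (1.0 equiv), MeCN, −20 to 0 °C, dark
Reagents that add atoms: N-iodosuccinimide, O=C1CCC(=O)N1I
Why: Electrophilic aromatic iodination of an activated phenol; 4 is mirror-symmetric, so its two free ortho carbons are equivalent and one equivalent of NIS should give a single mono-iodide.

Step 4
Reactants: 5 4-bromo-2-iodo-3,5-bis(methoxymethoxy)phenol
Product: 7 4-bromo-3,5-bis(methoxymethoxy)-2-(trimethylsilyl)phenol, via aryl trimethylsilyl ether 6 (not isolated)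
Conditions: HMDS, THF, 65 °C, concentrate; n-BuLi (1.05 equiv), THF, −78 °C; aq NH4Cl
Reagents that add atoms: hexamethyldisilazane, C[Si](C)(C)N[Si](C)(C)C
Why: O-silylation followed by iodine–lithium exchange, which is much faster than bromine–lithium exchange at −78 °C, and a retro-Brook (1,3 O-to-C) silyl shift driven by lithium phenoxide formation, leaving C–Br in place for the coupling.

Step 5
Reactants: 8 genkwanin (5-hydroxy-2-(4-hydroxyphenyl)-7-methoxy-4H-chromen-4-one)
Product: 9 5-(benzyloxy)-2-[4-(benzyloxy)phenyl]-7-methoxy-4H-chromen-4-one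
Conditions: BnBr (3 equiv), K2CO3 (4 equiv), DMF, 80 °C
Reagents that add atoms: benzyl bromide, BrCc1ccccc1
Why: Williamson ether synthesis; heating in DMF overcomes the hydrogen bond between the 5-OH and the C4 carbonyl, so both phenols are capped.

Step 6
Reactants: 9 5-(benzyloxy)-2-[4-(benzyloxy)phenyl]-7-methoxy-4H-chromen-4-one
Product: 10 5-(benzyloxy)-2-[4-(benzyloxy)phenyl]-8-iodo-7-methoxy-4H-chromen-4-one
Conditions: I2 (1.1 equiv), CF3CO2Ag (1.1 equiv), CH2Cl2, 0 °C to rt, dark
Reagents that add atoms: iodine, [I][I]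
Why: Silver-assisted electrophilic aromatic iodination; with O5 alkylated, 5,7-dialkoxyflavones react at C8, whose second neighbour is the tied-back ring oxygen, rather than at C6, which lies between two freely rotating alkoxy groups.

Step 7
Reactants: 10 5-(benzyloxy)-2-[4-(benzyloxy)phenyl]-8-iodo-7-methoxy-4H-chromen-4-one
Product: 11 5-(benzyloxy)-2-[4-(benzyloxy)phenyl]-7-methoxy-8-(4,4,5,5-tetramethyl-1,3,2-dioxaborolan-2-yl)-4H-chromen-4-one
Conditions: B2pin2 (1.5 equiv), PdCl2(dppf) (5 mol %), KOAc (3 equiv), 1,4-dioxane, 90 °C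
Reagents that add atoms: bis(pinacolato)diboron, CC1(C)OB(OC1(C)C)B1OC(C)(C)C(C)(C)O1
Why: Miyaura borylation of an aryl iodide; acetate is too weak a base to drive homocoupling, and the chromone and benzyl ethers are inert.

Step 8
Reactants: 7 4-bromo-3,5-bis(methoxymethoxy)-2-(trimethylsilyl)phenol; 11 the 8-borylated flavone
Product: 12 5-(benzyloxy)-2-[4-(benzyloxy)phenyl]-8-[4-hydroxy-2,6-bis(methoxymethoxy)-3-(trimethylsilyl)phenyl]-7-methoxy-4H-chromen-4-one
Conditions: Pd(OAc)2 (5 mol %), SPhos (10 mol %), K3PO4 (4 equiv), toluene–H2O 10:1, 90 °C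
Reagents that add atoms: none
Why: Suzuki–Miyaura coupling with a bulky electron-rich biaryl phosphine, the ligand class established for tetra-ortho-substituted biaryls; the extra base carries the phenol as phenoxide, and C–Si, MOM and benzyl groups should survive.

Step 9
Reactants: 12 the biaryl o-silylphenol
Product: 13 4-{5-(benzyloxy)-2-[4-(benzyloxy)phenyl]-7-methoxy-4-oxo-4H-chromen-8-yl}-3,5-bis(methoxymethoxy)-2-(trimethylsilyl)phenyl trifluoromethanesulfonate (aryne precursor)
Conditions: Tf2O (1.2 equiv), pyridine (3 equiv), CH2Cl2, −78 to 0 °C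
Reagents that add atoms: trifluoromethanesulfonic anhydride, O=S(=O)(OS(=O)(=O)C(F)(F)F)C(F)(F)F
Why: Standard O-triflation of an o-silylphenol; low temperature and excess pyridine keep the medium non-acidic, so neither protodesilylation of the electron-rich ring nor MOM loss should occur.

Step 10
Reactants: 13 the o-silylaryl triflate; 14 3-(4-methoxyphenyl)propiolic acid
Product: 17 8-[5,7-bis(methoxymethoxy)-2-(4-methoxyphenyl)-4-oxo-4H-chromen-6-yl]-5-(benzyloxy)-2-[4-(benzyloxy)phenyl]-7-methoxy-4H-chromen-4-one (protected target), via aryne 15 (not isolated), via 2-hydroxyaryl ynone 16 (not isolated)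
Conditions: 14 (1.5 equiv), CsF (4 equiv), THF (0.05 M), 125 °C, sealed tube
Reagents that add atoms: none
Why: Fluoride attacks silicon and triflate leaves, releasing the C4a≡C8a aryne 15 slowly from sparingly soluble CsF; the cesium propiolate adds through oxygen at C8a, the resulting C4a aryl anion attacks the ester carbonyl through a four-membered alkoxide, and opening of that ring moves the acyl group from O to C to give the phenoxide of ynone 16. The closest known reaction is the fluoride-induced insertion of arynes into the C–O bond of carboxylic acids in hot THF, which gives flavones directly when the acid is an arylpropiolic acid. Ring C closes by 6-endo-dig oxa-Michael addition of the C8a phenoxide to the anisyl-bearing alkyne carbon, with the acid proton ending at C3, and the aprotic medium favours this mode over 5-exo-dig aurone formation. No stereocentre is created. The selectivity needed is the orientation of addition, which decides between a 6-linked and an 8-linked flavone: the inductively withdrawing C5 OMOM group distorts the aryne so that C8a is the more linear, more electrophilic and less hindered carbon, and the developing negative charge at C4a sits next to that oxygen. The high temperature is needed so that the acyl shift outruns protonation of the aryl anion, which would stop at the aryl propiolate.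

Step 11
Reactants: 17 the protected target
Product: 18 8-[5,7-bis(methoxymethoxy)-2-(4-methoxyphenyl)-4-oxo-4H-chromen-6-yl]-5-hydroxy-2-(4-hydroxyphenyl)-7-methoxy-4H-chromen-4-one
Conditions: H2 (1 atm), 10% Pd/C, THF–EtOAc, rt
Reagents that add atoms: none
Why: Catalytic hydrogenolysis of aryl benzyl ethers; in a neutral aprotic solvent the MOM acetals stay in place, and the pyranone C2=C3 bonds, being part of vinylogous esters, are reduced much more slowly.

Step 12
Reactants: 18 the bis-MOM ether
Product: 19 8-[5,7-dihydroxy-2-(4-methoxyphenyl)-4-oxo-4H-chromen-6-yl]-5-hydroxy-2-(4-hydroxyphenyl)-7-methoxy-4H-chromen-4-one (target, CNP0290866.0)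
Conditions: 3 M aq HCl, MeOH–THF, 50 °C
Reagents that add atoms: none
Why: Acid-catalysed acetal exchange removes both MOM groups, while the aryl methyl ethers and both flavone cores are inert to dilute acid.

**Compound list**
1 | 2-bromoresorcinol | Oc1cccc(O)c1Br | starting material
2 | 2-bromo-1,3-bis(methoxymethoxy)benzene | COCOc1cccc(OCOC)c1Br | intermediate
3 | 2-[4-bromo-3,5-bis(methoxymethoxy)phenyl]-4,4,5,5-tetramethyl-1,3,2-dioxaborolane | COCOc1cc(cc(OCOC)c1Br)B1OC(C)(C)C(C)(C)O1 | intermediate (not isolated)
4 | 4-bromo-3,5-bis(methoxymethoxy)phenol | COCOc1cc(O)cc(OCOC)c1Br | intermediate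
5 | 4-bromo-2-iodo-3,5-bis(methoxymethoxy)phenol | COCOc1cc(O)c(I)c(OCOC)c1Br | intermediate
6 | [4-bromo-2-iodo-3,5-bis(methoxymethoxy)phenoxy]trimethylsilane | COCOc1cc(O[Si](C)(C)C)c(I)c(OCOC)c1Br | intermediate (not isolated)
7 | 4-bromo-3,5-bis(methoxymethoxy)-2-(trimethylsilyl)phenol | COCOc1cc(O)c([Si](C)(C)C)c(OCOC)c1Br | intermediate
8 | genkwanin | COc1cc(O)c2c(=O)cc(-c3ccc(O)cc3)oc2c1 | starting material
9 | 5,4'-di-O-benzylgenkwanin | COc1cc(OCc2ccccc2)c2c(=O)cc(-c3ccc(OCc4ccccc4)cc3)oc2c1 | intermediate
10 | 8-iodo-5,4'-di-O-benzylgenkwanin | COc1cc(OCc2ccccc2)c2c(=O)cc(-c3ccc(OCc4ccccc4)cc3)oc2c1I | intermediate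
11 | 5,4'-di-O-benzylgenkwanin 8-pinacol boronate | COc1cc(OCc2ccccc2)c2c(=O)cc(-c3ccc(OCc4ccccc4)cc3)oc2c1B1OC(C)(C)C(C)(C)O1 | intermediate
12 | biaryl o-silylphenol | COCOc1cc(O)c([Si](C)(C)C)c(OCOC)c1-c1c(OC)cc(OCc2ccccc2)c2c(=O)cc(-c3ccc(OCc4ccccc4)cc3)oc12 | intermediate
13 | biaryl o-silylaryl triflate (aryne precursor) | COCOc1cc(OS(=O)(=O)C(F)(F)F)c([Si](C)(C)C)c(OCOC)c1-c1c(OC)cc(OCc2ccccc2)c2c(=O)cc(-c3ccc(OCc4ccccc4)cc3)oc12 | intermediate
14 | 3-(4-methoxyphenyl)propiolic acid | COc1ccc(cc1)C#CC(=O)O | starting material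
15 | C4a≡C8a aryne | COCOC1=C(C(OCOC)=CC#C1)c1c(OC)cc(OCc2ccccc2)c2c(=O)cc(-c3ccc(OCc4ccccc4)cc3)oc12 | intermediate (not isolated)
16 | 2-hydroxyaryl 2-(4-methoxyphenyl)ethynyl ketone | COc1ccc(cc1)C#CC(=O)c1c(O)cc(OCOC)c(c1OCOC)-c1c(OC)cc(OCc2ccccc2)c2c(=O)cc(-c3ccc(OCc4ccccc4)cc3)oc12 | intermediate (not isolated)
17 | protected target (5,7-di-O-MOM, 5'',4'''-di-O-benzyl) | COc1ccc(cc1)-c1cc(=O)c2c(OCOC)c(c(OCOC)cc2o1)-c1c(OC)cc(OCc2ccccc2)c2c(=O)cc(-c3ccc(OCc4ccccc4)cc3)oc12 | intermediate
18 | 5,7-di-O-MOM target | COc1ccc(cc1)-c1cc(=O)c2c(OCOC)c(c(OCOC)cc2o1)-c1c(OC)cc(O)c2c(=O)cc(-c3ccc(O)cc3)oc12 | intermediate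
19 | CNP0290866.0 | COc1ccc(-c2cc(=O)c3c(O)c(-c4c(OC)cc(O)c5c(=O)cc(-c6ccc(O)cc6)oc45)c(O)cc3o2)cc1 | target

**Totals:** 12 steps. The longest linear sequence is 9 steps (steps 1–4 and 8–12).

**Steps most likely to fail**

Step 10. Three processes could erode the key step:
- protonation of the C4a aryl anion before the acyl shift, which stops at O-arylation;
- thermal decarboxylation of the propiolate;
- partial 5-exo closure.

The fallback sets out from 12 and returns at 17. Iodine monochloride (1 equiv, CH2Cl2, −78 °C) should replace silicon by iodine through ipso-substitution at C4a. This gives 5-(benzyloxy)-2-[4-(benzyloxy)phenyl]-8-[4-hydroxy-3-iodo-2,6-bis(methoxymethoxy)phenyl]-7-methoxy-4H-chromen-4-one F1, so the regiochemical information held by the C–Si bond passes to a C–I bond. A palladium-catalysed carbonylative coupling of this o-iodophenol with 4-ethynylanisole follows (CO at 20 bar, PdCl2(dppf), Et2NH, 120 °C). This is a known flavone annulation in which the amine steers closure to the 6-endo mode, and it should deliver 17.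

Step 8. Oxidative addition into the electron-rich, doubly flanked C–Br bond of the phenoxide may be slow. Protodeboronation of the boronate could then win, and hot aqueous base could erode the C–Si bond. The fallback reverses the polarity, uses no base, sets out from 7 and 10, and returns at 12.
- TBSCl/imidazole (DMF, rt) should give [4-bromo-3,5-bis(methoxymethoxy)-2-(trimethylsilyl)phenoxy](tert-butyl)dimethylsilane F2.
- n-BuLi (THF, −78 °C) followed by ZnCl2 should give the arylzinc chloride F3, whose metal is chelated by the two MOM groups.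
- Negishi coupling with iodide 10 (Pd2(dba)3, RuPhos, THF–NMP, 70 °C) should give the O-TBS biaryl F4.
- TBAF buffered with AcOH (THF, 0 °C) should free phenol 12.

Step 7. Hydrodeiodination and sluggish transmetalation at the doubly flanked C8 may dominate. The fallback replaces catalysis by halogen–metal exchange, sets out from 10, and returns at 11. n-BuLi is added at −100 °C to a THF solution of 10 and B(OiPr)3, so the 8-lithioflavone is trapped as it forms. Iodine–lithium exchange on 8-iodoflavones is known to outrun carbonyl addition. Mild acidic work-up should give the flavone-8-boronic acid F5, and pinacol with MgSO4 (CH2Cl2, rt) converts it into 11.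

**Further compounds**
F1 | step 10 | 5-(benzyloxy)-2-[4-(benzyloxy)phenyl]-8-[4-hydroxy-3-iodo-2,6-bis(methoxymethoxy)phenyl]-7-methoxy-4H-chromen-4-one | COCOc1cc(O)c(I)c(OCOC)c1-c1c(OC)cc(OCc2ccccc2)c2c(=O)cc(-c3ccc(OCc4ccccc4)cc3)oc12
F2 | step 8 | [4-bromo-3,5-bis(methoxymethoxy)-2-(trimethylsilyl)phenoxy](tert-butyl)dimethylsilane | COCOc1cc(O[Si](C)(C)C(C)(C)C)c([Si](C)(C)C)c(OCOC)c1Br
F3 | step 8 | [4-(tert-butyldimethylsilyloxy)-2,6-bis(methoxymethoxy)-3-(trimethylsilyl)phenyl]zinc chloride | COCOc1cc(O[Si](C)(C)C(C)(C)C)c([Si](C)(C)C)c(OCOC)c1[Zn]Cl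
F4 | step 8 | O-TBS ether of biaryl phenol 12 | COCOc1cc(O[Si](C)(C)C(C)(C)C)c([Si](C)(C)C)c(OCOC)c1-c1c(OC)cc(OCc2ccccc2)c2c(=O)cc(-c3ccc(OCc4ccccc4)cc3)oc12
F5 | step 7 | {5-(benzyloxy)-2-[4-(benzyloxy)phenyl]-7-methoxy-4-oxo-4H-chromen-8-yl}boronic acid | COc1cc(OCc2ccccc2)c2c(=O)cc(-c3ccc(OCc4ccccc4)cc3)oc2c1B(O)O
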